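**Plan**
Retrosynthesis: with two carboxyl groups put back on C3 and C5, ring A is cut at C2–C3 and C5–C6. Ring A is a phloroglucinol whose ether carbon C1 lies between the hydroxyl-bearing C2 and C6 and opposite the C4 hydroxyl, so C2–C1–C6 is an aryloxymalonate (ether oxygen already on C1) and C3–C4–C5 an acetonedicarboxylate.
Next the malonate C–O bond to ring B is cut, then the ether bonds B–O–C and C–O–D, each on the side of the unhindered carbon (C1 of ring C, C1 of ring D), leaving a doubly flanked phenol and an arylboronic acid.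
Forward: 4-bromo-2,6-difluorobenzaldehyde gives the ring C phenol 4, which after O-benzylation is also ring D. Boronic acid 8 (D) is coupled to 4 (C), and boronic acid 12 (CD) to the ring B salicylaldehyde 15; the formyl group of 15 then becomes the last benzyloxy group and its bromide the free hydroxyl.
Ring B is alkylated with a bromomalonate, ring A is closed last by the double Claisen condensation, and one hydrogenolysis–decarboxylation releases the target.
Stereochemistry: the target and every isolated intermediate are achiral; nothing has to be controlled.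

Key step: step 15

Remark: 30 is an air-sensitive polyphenol, so step 16 is assumed to be run and worked up under argon; sodium benzyloxide (NaOCH2Ph) is taken as the commercial 1.0 M solution in benzyl alcohol.

**Route**

Step 1
Reactants: 1 4-bromo-2,6-difluorobenzaldehyde
Product: 2 2,6-bis(benzyloxy)-4-bromobenzaldehyde
Conditions: NaOCH2Ph (1.0 M in BnOH, 2.3 equiv), THF, 0 °C → 50 °C
Reagents that add atoms: sodium benzyloxide [Na+].[O-]Cc1ccccc1
Why: The formyl group activates both ortho C–F bonds for addition–elimination (SNAr), and bromide para to it is a far poorer leaving group than fluoride, so the two fluorides should be replaced and the bromide kept.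

Step 2
Reactants: 2 2,6-bis(benzyloxy)-4-bromobenzaldehyde
Product: 4 2,6-bis(benzyloxy)-4-bromophenol, via aryl formate 3 (not isolated)
Conditions: 30% H2O2, (PhSe)2 (5 mol%), CH2Cl2, rt; then K2CO3 (cat.), MeOH, rt
Reagents that add atoms: hydrogen peroxide OO
Why: Baeyer–Villiger (Dakin-type) oxidation, in which the 2,6-dialkoxyaryl group migrates in preference to hydride and base-catalysed methanolysis of the formate frees the phenol.

Step 3
Reactants: 4 2,6-bis(benzyloxy)-4-bromophenol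
Product: 5 1,2,3-tris(benzyloxy)-5-bromobenzene
Conditions: BnBr, K2CO3, DMF, 60 °C
Reagents that add atoms: benzyl bromide BrCc1ccccc1
Why: Williamson O-benzylation of the phenoxide by SN2 on benzyl bromide.

Step 4
Reactants: 5 1,2,3-tris(benzyloxy)-5-bromobenzene
Product: 8 [3,4,5-tris(benzyloxy)phenyl]boronic acid, via aryllithium 6 (not isolated), via lithium aryltriisopropoxyborate 7 (not isolated)
Conditions: n-BuLi, THF, −78 °C; B(OiPr)3, −78 °C → rt; aq. HCl
Reagents that add atoms: triisopropyl borate CC(C)OB(OC(C)C)OC(C)C; water O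
Why: Bromine–lithium exchange at −78 °C is faster than deprotonation of the benzyl ethers, and the aryllithium is trapped by the borate ester and hydrolysed (lithiation–borylation).

Step 5
Reactants: 8 [3,4,5-tris(benzyloxy)phenyl]boronic acid; 4 2,6-bis(benzyloxy)-4-bromophenol
Product: 9 1,3-bis(benzyloxy)-5-bromo-2-[3,4,5-tris(benzyloxy)phenoxy]benzene
Conditions: Cu(OAc)2 (1 equiv), pyridine, 4 Å MS, CH2Cl2, O2 (1 atm), rt
Reagents that add atoms: none
Why: Chan–Lam oxidative C–O coupling, in which copper-bound phenoxide and aryl (after boron-to-copper transfer) reductively eliminate at room temperature; the reaction is known to accept 2,6-disubstituted phenols and to leave aryl bromides alone.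

Step 6
Reactants: 9 1,3-bis(benzyloxy)-5-bromo-2-[3,4,5-tris(benzyloxy)phenoxy]benzene
Product: 12 {3,5-bis(benzyloxy)-4-[3,4,5-tris(benzyloxy)phenoxy]phenyl}boronic acid, via aryllithium 10 (not isolated), via lithium aryltriisopropoxyborate 11 (not isolated)
Conditions: n-BuLi, THF, −78 °C; B(OiPr)3, −78 °C → rt; aq. HCl
Reagents that add atoms: triisopropyl borate CC(C)OB(OC(C)C)OC(C)C; water O
Why: Lithiation–borylation as in step 4; the bromide sits between two ring hydrogens and the ethers are inert at −78 °C.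

Step 7
Reactants: 13 2,3,4-trihydroxybenzaldehyde
Product: 14 3,4-bis(benzyloxy)-2-hydroxybenzaldehyde
Conditions: BnBr (2.1 equiv), K2CO3 (2.2 equiv), DMF, rt
Reagents that add atoms: benzyl bromide BrCc1ccccc1
Why: Selective phenol alkylation: the 2-hydroxyl is held in a hydrogen bond to the formyl group and gives the least nucleophilic phenoxide, so two equivalents of benzyl bromide should go to O4 and O3, as is usual for 2,3,4-trihydroxyaryl carbonyl compounds.

Step 8
Reactants: 14 3,4-bis(benzyloxy)-2-hydroxybenzaldehyde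
Product: 15 3,4-bis(benzyloxy)-5-bromo-2-hydroxybenzaldehyde
Conditions: NBS, MeCN, 0 °C → rt
Reagents that add atoms: N-bromosuccinimide O=C1CCC(=O)N1Br
Why: Electrophilic aromatic bromination at C5, which is para to the free hydroxyl and ortho to a benzyloxy group; C6 is ortho to the formyl group and not activated by the hydroxyl.

Step 9
Reactants: 12 {3,5-bis(benzyloxy)-4-[3,4,5-tris(benzyloxy)phenoxy]phenyl}boronic acid; 15 3,4-bis(benzyloxy)-5-bromo-2-hydroxybenzaldehyde
Product: 16 3,4-bis(benzyloxy)-2-{3,5-bis(benzyloxy)-4-[3,4,5-tris(benzyloxy)phenoxy]phenoxy}-5-bromobenzaldehyde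
Conditions: Cu(OAc)2 (1 equiv), pyridine, 4 Å MS, CH2Cl2, O2 (1 atm), rt
Reagents that add atoms: none
Why: Chan–Lam coupling as in step 5; boron sits on the unhindered C1 of ring C so only the phenol partner is crowded, and the neutral room-temperature conditions spare the aldehyde and the aryl bromide.

Step 10
Reactants: 16 3,4-bis(benzyloxy)-2-{3,5-bis(benzyloxy)-4-[3,4,5-tris(benzyloxy)phenoxy]phenoxy}-5-bromobenzaldehyde
Product: 18 3,4-bis(benzyloxy)-2-{3,5-bis(benzyloxy)-4-[3,4,5-tris(benzyloxy)phenoxy]phenoxy}-5-bromophenol, via aryl formate 17 (not isolated)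
Conditions: 30% H2O2, (PhSe)2 (5 mol%), CH2Cl2, rt; then K2CO3 (cat.), MeOH–THF, rt
Reagents that add atoms: hydrogen peroxide OO
Why: Baeyer–Villiger (Dakin-type) oxidation: the ring B aryl group, with an ortho aryloxy and a para benzyloxy donor, migrates, and the selenium-catalysed peroxide is selective for the aldehyde over the electron-rich arenes.

Step 11
Reactants: 18 3,4-bis(benzyloxy)-2-{3,5-bis(benzyloxy)-4-[3,4,5-tris(benzyloxy)phenoxy]phenoxy}-5-bromophenol
Product: 19 2,3,5-tris(benzyloxy)-4-{3,5-bis(benzyloxy)-4-[3,4,5-tris(benzyloxy)phenoxy]phenoxy}-1-bromobenzene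
Conditions: BnBr, K2CO3, DMF, 50 °C
Reagents that add atoms: benzyl bromide BrCc1ccccc1
Why: Williamson O-benzylation; the new benzyloxy group completes the pair of oxygens flanking the B–O–C ether.

Step 12
Reactants: 19 2,3,5-tris(benzyloxy)-4-{3,5-bis(benzyloxy)-4-[3,4,5-tris(benzyloxy)phenoxy]phenoxy}-1-bromobenzene
Product: 22 2,3,5-tris(benzyloxy)-4-{3,5-bis(benzyloxy)-4-[3,4,5-tris(benzyloxy)phenoxy]phenoxy}phenol, via aryllithium 20 (not isolated), via lithium aryltrimethoxyborate 21 (not isolated)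
Conditions: n-BuLi, THF, −78 °C; B(OMe)3, −78 → 0 °C; then AcOH, 30% H2O2, 0 °C → rt
Reagents that add atoms: hydrogen peroxide OO
Why: One-pot lithiation–borylation–oxidation: bromine–lithium exchange, trapping on boron, and peroxide-induced 1,2-shift of the aryl group from boron to oxygen turn the aryl bromide into the phenol.

Step 13
Reactants: 23 dibenzyl malonate
Product: 24 dibenzyl 2-bromomalonate
Conditions: Br2 (1.0 equiv), CH2Cl2, 0 °C → rt
Reagents that add atoms: bromine BrBr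
Why: Acid-autocatalysed α-bromination of the malonate through its enol, held at the monobromide by stoichiometry.

Step 14
Reactants: 22 2,3,5-tris(benzyloxy)-4-{3,5-bis(benzyloxy)-4-[3,4,5-tris(benzyloxy)phenoxy]phenoxy}phenol; 24 dibenzyl 2-bromomalonate
Product: 25 dibenzyl 2-(2,3,5-tris(benzyloxy)-4-{3,5-bis(benzyloxy)-4-[3,4,5-tris(benzyloxy)phenoxy]phenoxy}phenoxy)malonate
Conditions: K2CO3, acetone, rt → 40 °C
Reagents that add atoms: none
Why: SN2 O-alkylation of the phenoxide by the doubly activated secondary bromide, the standard route to aryloxymalonates.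

Step 15
Reactants: 25 dibenzyl 2-(2,3,5-tris(benzyloxy)-4-{3,5-bis(benzyloxy)-4-[3,4,5-tris(benzyloxy)phenoxy]phenoxy}phenoxy)malonate; 26 dibenzyl 3-oxopentanedioate
Product: 28 dibenzyl 2,4,6-trihydroxy-5-(2,3,5-tris(benzyloxy)-4-{3,5-bis(benzyloxy)-4-[3,4,5-tris(benzyloxy)phenoxy]phenoxy}phenoxy)benzene-1,3-dicarboxylate, via acyclic triester 27 (not isolated)
Conditions: NaOCH2Ph (1.0 M in BnOH, 3 equiv), toluene, 90 °C, 26 added over 4 h; then aq. HCl, 0 °C
Reagents that add atoms: none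
Why: Proposed new method: a methylene carbon of the sodium enolate of 26 adds to one ester carbonyl of the small neutral fraction of 25 and benzyloxide leaves (intermolecular Claisen acylation) to give acyclic triester 27, whose other ketoester methylene then attacks the second malonate-derived ester in a 6-exo-trig Dieckmann closure; the cyclohexane-1,3,5-trione so formed still carries the C1 hydrogen of the malonate and tautomerises to the arene, which is held as its phenoxide. The closest known reaction type is the alkoxide-mediated (3+3) condensation of dialkyl malonates with dialkyl acetonedicarboxylates to phloroglucinol dicarboxylates; an aryloxymalonate has not been shown in it. The aryloxy group should be a spectator, since it raises the electrophilicity of both ester carbonyls and has no elimination pathway from the enolate. Ring A is the only ring closed and no stereocentre is created. The step needs C- over O-acylation in the closure and cross- over self-condensation of 26: all acylations, enol-lactone formation included, are reversible in benzyloxide while aromatisation is not, the alkoxide matches every ester so nothing is scrambled, and 26 is kept at low concentration by slow addition to hot 25.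

Step 16
Reactants: 28 dibenzyl 2,4,6-trihydroxy-5-(2,3,5-tris(benzyloxy)-4-{3,5-bis(benzyloxy)-4-[3,4,5-tris(benzyloxy)phenoxy]phenoxy}phenoxy)benzene-1,3-dicarboxylate
Product: 30 5-{2,6-dihydroxy-4-[2,3,6-trihydroxy-4-(2,4,6-trihydroxyphenoxy)phenoxy]phenoxy}benzene-1,2,3-triol, via octahydroxy diacid 29 (not isolated)
Conditions: H2 (1 atm), 10% Pd/C, THF–MeOH, rt; filter under Ar; then H2O, 60 °C
Reagents that add atoms: none
Why: Hydrogenolysis on Pd/C cleaves all eight benzyl ethers and both benzyl esters, and the resulting 2,4,6-trihydroxyisophthalic acid loses two CO2 through ipso-protonation of the electron-rich ring, as phloroglucinol carboxylic acids do on gentle warming.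

**Compound list**
1 | 4-bromo-2,6-difluorobenzaldehyde | O=Cc1c(F)cc(Br)cc1F | starting material
2 | 2,6-bis(benzyloxy)-4-bromobenzaldehyde | O=Cc1c(OCc2ccccc2)cc(Br)cc1OCc1ccccc1 | intermediate
3 | 2,6-bis(benzyloxy)-4-bromophenyl formate | O=COc1c(OCc2ccccc2)cc(Br)cc1OCc1ccccc1 | intermediate
4 | 2,6-bis(benzyloxy)-4-bromophenol | Oc1c(OCc2ccccc2)cc(Br)cc1OCc1ccccc1 | intermediate
5 | 1,2,3-tris(benzyloxy)-5-bromobenzene | Brc1cc(OCc2ccccc2)c(OCc2ccccc2)c(OCc2ccccc2)c1 | intermediate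
6 | [3,4,5-tris(benzyloxy)phenyl]lithium | [Li]c1cc(OCc2ccccc2)c(OCc2ccccc2)c(OCc2ccccc2)c1 | intermediate
7 | lithium triisopropoxy[3,4,5-tris(benzyloxy)phenyl]borate | [Li+].CC(C)O[B-](OC(C)C)(OC(C)C)c1cc(OCc2ccccc2)c(OCc2ccccc2)c(OCc2ccccc2)c1 | intermediate
8 | [3,4,5-tris(benzyloxy)phenyl]boronic acid | OB(O)c1cc(OCc2ccccc2)c(OCc2ccccc2)c(OCc2ccccc2)c1 | intermediate
9 | 1,3-bis(benzyloxy)-5-bromo-2-[3,4,5-tris(benzyloxy)phenoxy]benzene | Brc1cc(OCc2ccccc2)c(Oc2cc(OCc3ccccc3)c(OCc3ccccc3)c(OCc3ccccc3)c2)c(OCc2ccccc2)c1 | intermediate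
10 | {3,5-bis(benzyloxy)-4-[3,4,5-tris(benzyloxy)phenoxy]phenyl}lithium | [Li]c1cc(OCc2ccccc2)c(Oc2cc(OCc3ccccc3)c(OCc3ccccc3)c(OCc3ccccc3)c2)c(OCc2ccccc2)c1 | intermediate
11 | lithium triisopropoxy{3,5-bis(benzyloxy)-4-[3,4,5-tris(benzyloxy)phenoxy]phenyl}borate | [Li+].CC(C)O[B-](OC(C)C)(OC(C)C)c1cc(OCc2ccccc2)c(Oc2cc(OCc3ccccc3)c(OCc3ccccc3)c(OCc3ccccc3)c2)c(OCc2ccccc2)c1 | intermediate
12 | {3,5-bis(benzyloxy)-4-[3,4,5-tris(benzyloxy)phenoxy]phenyl}boronic acid | OB(O)c1cc(OCc2ccccc2)c(Oc2cc(OCc3ccccc3)c(OCc3ccccc3)c(OCc3ccccc3)c2)c(OCc2ccccc2)c1 | intermediate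
13 | 2,3,4-trihydroxybenzaldehyde | O=Cc1ccc(O)c(O)c1O | starting material
14 | 3,4-bis(benzyloxy)-2-hydroxybenzaldehyde | O=Cc1ccc(OCc2ccccc2)c(OCc2ccccc2)c1O | intermediate
15 | 3,4-bis(benzyloxy)-5-bromo-2-hydroxybenzaldehyde | O=Cc1cc(Br)c(OCc2ccccc2)c(OCc2ccccc2)c1O | intermediate
16 | 3,4-bis(benzyloxy)-2-{3,5-bis(benzyloxy)-4-[3,4,5-tris(benzyloxy)phenoxy]phenoxy}-5-bromobenzaldehyde | O=Cc1cc(Br)c(OCc2ccccc2)c(OCc2ccccc2)c1Oc1cc(OCc2ccccc2)c(Oc2cc(OCc3ccccc3)c(OCc3ccccc3)c(OCc3ccccc3)c2)c(OCc2ccccc2)c1 | intermediate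
17 | 3,4-bis(benzyloxy)-2-{3,5-bis(benzyloxy)-4-[3,4,5-tris(benzyloxy)phenoxy]phenoxy}-5-bromophenyl formate | O=COc1cc(Br)c(OCc2ccccc2)c(OCc2ccccc2)c1Oc1cc(OCc2ccccc2)c(Oc2cc(OCc3ccccc3)c(OCc3ccccc3)c(OCc3ccccc3)c2)c(OCc2ccccc2)c1 | intermediate
18 | 3,4-bis(benzyloxy)-2-{3,5-bis(benzyloxy)-4-[3,4,5-tris(benzyloxy)phenoxy]phenoxy}-5-bromophenol | Oc1cc(Br)c(OCc2ccccc2)c(OCc2ccccc2)c1Oc1cc(OCc2ccccc2)c(Oc2cc(OCc3ccccc3)c(OCc3ccccc3)c(OCc3ccccc3)c2)c(OCc2ccccc2)c1 | intermediate
19 | 2,3,5-tris(benzyloxy)-4-{3,5-bis(benzyloxy)-4-[3,4,5-tris(benzyloxy)phenoxy]phenoxy}-1-bromobenzene | Brc1cc(OCc2ccccc2)c(Oc2cc(OCc3ccccc3)c(Oc3cc(OCc4ccccc4)c(OCc4ccccc4)c(OCc4ccccc4)c3)c(OCc3ccccc3)c2)c(OCc2ccccc2)c1OCc1ccccc1 | intermediate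
20 | (2,3,5-tris(benzyloxy)-4-{3,5-bis(benzyloxy)-4-[3,4,5-tris(benzyloxy)phenoxy]phenoxy}phenyl)lithium | [Li]c1cc(OCc2ccccc2)c(Oc2cc(OCc3ccccc3)c(Oc3cc(OCc4ccccc4)c(OCc4ccccc4)c(OCc4ccccc4)c3)c(OCc3ccccc3)c2)c(OCc2ccccc2)c1OCc1ccccc1 | intermediate
21 | lithium trimethoxy(2,3,5-tris(benzyloxy)-4-{3,5-bis(benzyloxy)-4-[3,4,5-tris(benzyloxy)phenoxy]phenoxy}phenyl)borate | [Li+].CO[B-](OC)(OC)c1cc(OCc2ccccc2)c(Oc2cc(OCc3ccccc3)c(Oc3cc(OCc4ccccc4)c(OCc4ccccc4)c(OCc4ccccc4)c3)c(OCc3ccccc3)c2)c(OCc2ccccc2)c1OCc1ccccc1 | intermediate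
22 | 2,3,5-tris(benzyloxy)-4-{3,5-bis(benzyloxy)-4-[3,4,5-tris(benzyloxy)phenoxy]phenoxy}phenol | Oc1cc(OCc2ccccc2)c(Oc2cc(OCc3ccccc3)c(Oc3cc(OCc4ccccc4)c(OCc4ccccc4)c(OCc4ccccc4)c3)c(OCc3ccccc3)c2)c(OCc2ccccc2)c1OCc1ccccc1 | intermediate
23 | dibenzyl malonate | O=C(CC(=O)OCc1ccccc1)OCc1ccccc1 | starting material
24 | dibenzyl 2-bromomalonate | O=C(OCc1ccccc1)C(Br)C(=O)OCc1ccccc1 | intermediate
25 | dibenzyl 2-(2,3,5-tris(benzyloxy)-4-{3,5-bis(benzyloxy)-4-[3,4,5-tris(benzyloxy)phenoxy]phenoxy}phenoxy)malonate | O=C(OCc1ccccc1)C(C(=O)OCc1ccccc1)Oc1cc(OCc2ccccc2)c(Oc2cc(OCc3ccccc3)c(Oc3cc(OCc4ccccc4)c(OCc4ccccc4)c(OCc4ccccc4)c3)c(OCc3ccccc3)c2)c(OCc2ccccc2)c1OCc1ccccc1 | intermediate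
26 | dibenzyl 3-oxopentanedioate | O=C(CC(=O)OCc1ccccc1)CC(=O)OCc1ccccc1 | starting material
27 | dibenzyl 4-(benzyloxycarbonyl)-3,5-dioxo-2-(2,3,5-tris(benzyloxy)-4-{3,5-bis(benzyloxy)-4-[3,4,5-tris(benzyloxy)phenoxy]phenoxy}phenoxy)heptanedioate | O=C(OCc1ccccc1)CC(=O)C(C(=O)OCc1ccccc1)C(=O)C(C(=O)OCc1ccccc1)Oc1cc(OCc2ccccc2)c(Oc2cc(OCc3ccccc3)c(Oc3cc(OCc4ccccc4)c(OCc4ccccc4)c(OCc4ccccc4)c3)c(OCc3ccccc3)c2)c(OCc2ccccc2)c1OCc1ccccc1 | intermediate
28 | dibenzyl 2,4,6-trihydroxy-5-(2,3,5-tris(benzyloxy)-4-{3,5-bis(benzyloxy)-4-[3,4,5-tris(benzyloxy)phenoxy]phenoxy}phenoxy)benzene-1,3-dicarboxylate | Oc1c(C(=O)OCc2ccccc2)c(O)c(C(=O)OCc2ccccc2)c(O)c1Oc1cc(OCc2ccccc2)c(Oc2cc(OCc3ccccc3)c(Oc3cc(OCc4ccccc4)c(OCc4ccccc4)c(OCc4ccccc4)c3)c(OCc3ccccc3)c2)c(OCc2ccccc2)c1OCc1ccccc1 | intermediate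
29 | 2,4,6-trihydroxy-5-(2,3,5-trihydroxy-4-{3,5-dihydroxy-4-[3,4,5-trihydroxyphenoxy]phenoxy}phenoxy)benzene-1,3-dicarboxylic acid | Oc1c(C(=O)O)c(O)c(C(=O)O)c(O)c1Oc1cc(O)c(Oc2cc(O)c(Oc3cc(O)c(O)c(O)c3)c(O)c2)c(O)c1O | intermediate
30 | 5-{2,6-dihydroxy-4-[2,3,6-trihydroxy-4-(2,4,6-trihydroxyphenoxy)phenoxy]phenoxy}benzene-1,2,3-triol (CNP0018315.0) | Oc1cc(O)c(Oc2cc(O)c(Oc3cc(O)c(Oc4cc(O)c(O)c(O)c4)c(O)c3)c(O)c2O)c(O)c1 | target

**Count and risks**
Total steps: 16. Longest linear sequence: 13 steps (1, 2, 3, 4, 5, 6, 9, 10, 11, 12, 14, 15, 16), from compound 1.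

Steps most likely to fail:

Step 15 (ring A annulation). Both partners are present mainly as enolates, so the cross-acylation may be slower than the self-condensation or retro-Claisen cleavage of 26. Ring closure through oxygen may also drain material into a pyranone that does not revert, and long heating in benzyloxide may cleave benzyl esters. The fallback uses known chemistry and brings ring A in ready-made. Commercial 2,4,6-trihydroxybenzaldehyde is perbenzylated (BnBr, K2CO3, DMF) to 2,4,6-tris(benzyloxy)benzaldehyde F1. This is oxidised (H2O2, (PhSe)2; then K2CO3, MeOH) through 2,4,6-tris(benzyloxy)phenyl formate F2 to 2,4,6-tris(benzyloxy)phenol F3. Ullmann ether coupling of F3 with bromide 19 (CuI, picolinic acid, K3PO4, DMSO, 100 °C) should give 1,3,5-tris(benzyloxy)-2-(2,3,5-tris(benzyloxy)-4-{3,5-bis(benzyloxy)-4-[3,4,5-tris(benzyloxy)phenoxy]phenoxy}phenoxy)benzene F4. Hydrogenolysis of F4 (H2, Pd/C) then gives the target. The fallback sets out from 19 and comes back to the route at 30.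

Step 9 (second Chan–Lam coupling). The phenoxide of 15 is electron-poor and chelates copper through the neighbouring formyl group, so C–O bond formation may stall while 12 is lost to protodeboronation and homocoupling. In the fallback the formyl group of 15 is masked first (ethylene glycol, TsOH, toluene, water removal) to give 2-[3,4-bis(benzyloxy)-5-bromo-2-hydroxyphenyl]-1,3-dioxolane F5, a non-chelating, electron-richer 2,6-disubstituted phenol of the kind coupled in step 5. Chan–Lam coupling of F5 with 12 should give 2-(3,4-bis(benzyloxy)-2-{3,5-bis(benzyloxy)-4-[3,4,5-tris(benzyloxy)phenoxy]phenoxy}-5-bromophenyl)-1,3-dioxolane F6, and aqueous HCl in THF unmasks the aldehyde. The fallback sets out from 15 and comes back to the route at 16.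

Step 14 (O-alkylation with the bromomalonate). The electron-rich phenoxide of 22 may attack bromine instead of carbon, which transfers bromine to the arene and reduces 24 to dibenzyl malonate; the acidic product may also be alkylated a second time. The fallback forms the same C–O bond without base or halogen. Diazo transfer to 23 (4-acetamidobenzenesulfonyl azide, Et3N, MeCN) gives dibenzyl 2-diazomalonate F7, and Rh2(OAc)4-catalysed O–H insertion of its carbenoid into phenol 22 (toluene, 80 °C) should give the aryloxymalonate. The fallback sets out from 22 and 23 and comes back to the route at 25.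

**Further compounds**
F1 | step 15 | 2,4,6-tris(benzyloxy)benzaldehyde | O=Cc1c(OCc2ccccc2)cc(OCc2ccccc2)cc1OCc1ccccc1
F2 | step 15 | 2,4,6-tris(benzyloxy)phenyl formate | O=COc1c(OCc2ccccc2)cc(OCc2ccccc2)cc1OCc1ccccc1
F3 | step 15 | 2,4,6-tris(benzyloxy)phenol | Oc1c(OCc2ccccc2)cc(OCc2ccccc2)cc1OCc1ccccc1
F4 | step 15 | 1,3,5-tris(benzyloxy)-2-(2,3,5-tris(benzyloxy)-4-{3,5-bis(benzyloxy)-4-[3,4,5-tris(benzyloxy)phenoxy]phenoxy}phenoxy)benzene | c1ccccc1COc1cc(OCc2ccccc2)c(Oc2cc(OCc3ccccc3)c(Oc3cc(OCc4ccccc4)c(Oc4cc(OCc5ccccc5)c(OCc5ccccc5)c(OCc5ccccc5)c4)c(OCc4ccccc4)c3)c(OCc3ccccc3)c2OCc2ccccc2)c(OCc2ccccc2)c1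
F5 | step 9 | 2-[3,4-bis(benzyloxy)-5-bromo-2-hydroxyphenyl]-1,3-dioxolane | Oc1c(C2OCCO2)cc(Br)c(OCc2ccccc2)c1OCc1ccccc1
F6 | step 9 | 2-(3,4-bis(benzyloxy)-2-{3,5-bis(benzyloxy)-4-[3,4,5-tris(benzyloxy)phenoxy]phenoxy}-5-bromophenyl)-1,3-dioxolane | Brc1cc(C2OCCO2)c(Oc2cc(OCc3ccccc3)c(Oc3cc(OCc4ccccc4)c(OCc4ccccc4)c(OCc4ccccc4)c3)c(OCc3ccccc3)c2)c(OCc2ccccc2)c1OCc1ccccc1
F7 | step 14 | dibenzyl 2-diazomalonate | [N-]=[N+]=C(C(=O)OCc1ccccc1)C(=O)OCc1ccccc1
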